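The seven-membered ring C1–C2–C3–C4–C9–C10–C11 is annulated onto a preformed cyclohexenone (ring C5–C10) by making its two missing bonds in one flask: C4–C9, which also closes the cyclobutane of the bicyclo[3.1.1]heptenone, and C1–C11, between the two future angelate carbons. The precursor is an α′-diazo cyclohexenone carrying a formyl group (C11) on quaternary C10 and, cis to it on C5, a CH2–CMe2–C(O)CH3 arm. A rhodium carbenoid at C9 inserts into a C4–H bond; base then closes C1 onto the aldehyde by aldol cyclodehydration. Exploited feature: the C4 methylene on C5 sits 1,3 to C9 on ring C5–C10, and C9 has no 1,5 C–H bond.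

Key step: step 13

Locants used throughout: C1 and C11 are the two angeloyloxy carbons (C1 next to the carbinol C2); C3 = CMe2; C4 = cyclobutane CH; C5 = bridgehead next to C6 (CHCH3); C7 = CH2; C8 = C=O; C9 = bridgehead next to C8; C10 = C(CH3) bridge.

Assumption: the methoxy-bearing carbon in 6–9, 13 and 14 and the carbinol carbon in 14–17 are carried as epimer mixtures; both centres are erased later (steps 10 and 12).

Step 1
Reactants: 1 5-hydroxy-4-methylfuran-2(5H)-one; 2 (+)-menthol
Product: 3 (5S)-5-[(1S,2R,5S)-menthyloxy]-4-methylfuran-2(5H)-one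
Conditions: CSA (cat.), toluene, reflux, Dean–Stark; crystallisation (hexane), mother liquor re-equilibrated with CSA
Reagents that add atoms: none
Why: Acid-catalysed acetalisation of the pseudo-acid, in which the acetal centre epimerises under the conditions and the (5S) epimer should be collected by crystallisation, as with the parent menthyloxyfuranones.

Step 2
Reactants: 4 (E)-4-methoxybut-3-en-2-one
Product: 5 (E)-1-methoxy-3-(tert-butyldimethylsilyloxy)buta-1,3-diene
Conditions: TBSOTf, Et3N, Et2O, 0 °C
Reagents that add atoms: tert-butyldimethylsilyl triflate CC(C)(C)[Si](C)(C)OS(=O)(=O)C(F)(F)F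
Why: Soft enolisation and O-silylation of the vinylogous ester gives the Danishefsky-type diene in its hydrolytically more robust TBS form.

Step 3
Reactants: 3 menthyloxybutenolide; 5 silyloxydiene
Product: 6 cis-fused cycloadduct (TBS enol ether C7=C8, OMe on C6, lactone carbonyl = C4, acetal carbon = C11, methyl on C10)
Conditions: toluene, BHT (cat.), 120 °C, sealed tube
Reagents that add atoms: none
Why: Diels–Alder reaction in which the nucleophilic CH2 terminus of the diene bonds to the β-carbon of the butenolide (C10, quaternary), the diene adds anti to the menthyloxy group (absolute control of C5 and C10), and the cis ring fusion places C4 and C11 cis.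

Step 4
Reactants: 6 cycloadduct
Product: 7 diol (C4H2OH on C5, C11H2OH on C10, TBS enol ether retained)
Conditions: LiAlH4, THF, 0 °C; Fieser work-up
Reagents that add atoms: none
Why: Hydride reduction of the acyloxy acetal delivers both primary alcohols and releases the auxiliary, while the silyl enol ether is inert.

Step 5
Reactants: 7 diol
Product: 8 C4 mono-tosylate
Conditions: TsCl (1.05 equiv), pyridine, CH2Cl2, 0 °C
Reagents that add atoms: p-toluenesulfonyl chloride Cc1ccc(cc1)S(Cl)(=O)=O
Why: Sulfonylation should select the less hindered primary alcohol on C4 over the neopentyl C11 alcohol.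

Step 6
Reactants: 8 mono-tosylate
Product: 9 C11 triethylsilyl ether tosylate
Conditions: Et3SiCl, imidazole, DMF, 0 °C
Reagents that add atoms: chlorotriethylsilane CC[Si](Cl)(CC)CC
Why: Silylation blocks the C11 hydroxyl, whose alkoxide would otherwise displace the tosylate to a tetrahydrofuran in step 8.

Step 7
Reactants: 10 3-methylbutan-2-one
Product: 11 3-methyl-2-(trimethylsilyloxy)but-2-ene
Conditions: Me3SiCl, Et3N, DMF, 130 °C
Reagents that add atoms: chlorotrimethylsilane C[Si](C)(C)Cl
Why: Equilibrating silylation gives the more substituted (thermodynamic) silyl enol ether, purified by distillation.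

Step 8
Reactants: 11 silyl enol ether; 9 tosylate
Product: 13 methyl ketone (C5–CH2–CMe2–C(O)CH3 arm), via lithium 3-methylbut-2-en-2-olate 12 (not isolated)
Conditions: MeLi, THF, 0 °C; then 9, LiI (cat.), DMPU, 0 to 40 °C
Reagents that add atoms: none
Why: MeLi unmasks the regiodefined tetrasubstituted enolate, whose SN2 C-alkylation by the primary tosylate forms the C3–C4 bond and the gem-dimethyl quaternary carbon.

Step 9
Reactants: 13 methyl ketone
Product: 14 secondary carbinol (C2 epimers)
Conditions: NaBH4, EtOH, 0 °C
Reagents that add atoms: none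
Why: Borohydride reduction masks the methyl ketone, whose CH3 would otherwise compete in the enolisation of step 11.

Step 10
Reactants: 14 carbinol
Product: 15 enone diol (C8 enone with C6=C7, C2–OH, C11–OH)
Conditions: 1 M HCl, THF, 0 to 23 °C
Reagents that add atoms: none
Why: Acid hydrolysis of the silyl enol ether followed by β-elimination of methanol gives the cyclohexenone and cleaves the triethylsilyl ether in the same operation, and the short cold exposure should keep conjugate addition of the freed hydroxyls to the enone at bay.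

Step 11
Reactants: 15 enone diol
Product: 17 α′-diazo enone diol (diazo on C9), via C9-trifluoroacetyl ketone 16 (not isolated)
Conditions: LiN(SiMe3)2 (3.3 equiv), THF, −78 °C; CF3CO2CH2CF3 (3.5 equiv); then MsN3, Et3N, H2O, MeCN, 23 °C
Reagents that add atoms: methanesulfonyl azide CS(=O)(=O)N=[N+]=[N-]
Why: Detrifluoroacetylative diazo transfer, in which the excess base first turns both hydroxyls into alkoxides, C9 is the only kinetic enolisation site of the enone, and O-trifluoroacetates formed on the alkoxides are cleaved by the aqueous amine of the transfer stage.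

Step 12
Reactants: 17 diazo enone diol
Product: 18 α′-diazo enone keto aldehyde (C2 methyl ketone, C11 aldehyde)
Conditions: Dess–Martin periodinane, NaHCO3, CH2Cl2, 23 °C
Reagents that add atoms: none
Why: Buffered Dess–Martin oxidation converts both alcohols without touching the acceptor-stabilised diazo ketone.

Step 13
Reactants: 18 diazo keto aldehyde
Product: 20 tricyclic bis-enone (C4–C9 and C1=C11 formed; enones at C8 and C2), via cyclobutane keto aldehyde 19 (not isolated)
Conditions: Rh2(esp)2 (1 mol %; esp = α,α,α′,α′-tetramethyl-1,3-benzenedipropanoate), CH2Cl2, 0 to 23 °C; then DBU (2 equiv), 40 °C, same flask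
Reagents that add atoms: none
Why: Rh2(esp)2 turns the diazo ketone into an electrophilic carbenoid at C9 that inserts into the pseudo-axial C4–H bond with loss of N2 (19); DBU then enolises the methyl ketone (C3 is quaternary, so only towards C1), C1 adds to the non-enolisable C11 aldehyde and the aldol dehydrates to the cycloheptenone. The closest known reaction types are the intramolecular C–H insertion of α-diazo ketone rhodium carbenoids, which closes four-membered rings in rigid substrates that offer no δ C–H bond, and the aldol cyclodehydration of keto aldehydes. Ring closures: the cyclobutane, and with it the second six-membered ring of the bicyclo[3.1.1]heptenone, by 1,4-C–H insertion across ring positions C5 and C9; the seven-membered ring by a 7-(enolendo)-exo-trig aldol, preorganised because C3 and C11 end up cis-1,3 on the new cyclobutane. New stereocentres: C9 becomes a bridgehead fixed by the existing C5 and C10 centres (only the cis-bridged bicycle can form), and C4 is set by insertion into the hydrogen that leaves the bulky CMe2 arm exo, away from the three-carbon enone bridge. The selectivity needed is C4–H insertion over other carbenoid pathways: C10 is quaternary (no 1,2-hydride shift), C6 and C7 are sp2 and C3 is quaternary, so no 1,5 C–H bond exists, and the C4 methylene sits cis to the formyl group and directly over C9. The remaining competitors (insertion into a C3 methyl C–H bond, ylide formation at the C2 ketone oxygen, 1,2-shift of the formyl group) are the main risk and are dealt with below.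

Step 14
Reactants: 20 tricyclic bis-enone
Product: 21 C6-methyl trimethylsilyl enol ether (C7=C8–OSiMe3; C2 enone untouched)
Conditions: Me2CuLi (from CuI, MeLi), Me3SiCl, THF, −78 °C; Et3N quench
Reagents that add atoms: lithium dimethylcuprate [Li+].C[Cu-]C; chlorotrimethylsilane C[Si](C)(C)Cl
Why: Cuprate conjugate addition to the bicyclo[3.1.1]heptenone occurs anti to the C10 bridge, whose methyl shields that face, so the C6 methyl ends up syn to the C4 bridge; the second enone has a neopentyl β-carbon (C11) and should react more slowly, and the enolate is trapped to mask C8.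

Step 15
Reactants: 21 silyl enol ether enone
Product: 23 allylic alcohol ketone (C2–OH on the C5/C6 side of the seven-membered ring; C8 ketone), via silyl enol ether carbinol 22 (not isolated)
Conditions: (S)-2-methyl-CBS-oxazaborolidine (0.2 equiv), catecholborane, toluene, −78 °C; then 0.5 M aqueous citric acid, THF, 0 °C
Reagents that add atoms: none
Why: Corey–Bakshi–Shibata reduction under reagent control (CMe2 as the large group) sets C2, which the nearly symmetric surroundings of the four-carbon bridge could not control, and the mildly acidic work-up cleaves the silyl enol ether without ionising the allylic alcohol.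

Step 16
Reactants: 23 allylic alcohol
Product: 24 C2 tert-butyldimethylsilyl ether
Conditions: TBSOTf, 2,6-lutidine, CH2Cl2, −78 °C
Reagents that add atoms: tert-butyldimethylsilyl triflate CC(C)(C)[Si](C)(C)OS(=O)(=O)C(F)(F)F
Why: Silylation of the hindered secondary alcohol keeps C2 free of acyl groups later and supplies the directing group for step 17.

Step 17
Reactants: 24 silyl ether
Product: 25 cis-C1,C11-diol (both hydroxyls trans to the C2 silyloxy group)
Conditions: OsO4 (5 mol %), NMO, acetone–H2O, 23 °C
Reagents that add atoms: N-methylmorpholine N-oxide C[N+]1([O-])CCOCC1; water O (oxygen passed on by osmium tetroxide O=[Os](=O)(=O)=O)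
Why: Catalytic syn-dihydroxylation of the cis alkene should occur anti to the allylic silyloxy group, the usual sense for osmylation of allylic ethers, giving the C1/C11 cis, C1/C2 trans triol pattern.

Step 18
Reactants: 25 cis-diol; 26 angelic acid
Product: 28 bis-angelate silyl ether, via angelic 2,4,6-trichlorobenzoic anhydride 27 (not isolated)
Conditions: 26 (6 equiv), 2,4,6-trichlorobenzoyl chloride (6 equiv), Et3N, toluene, 23 °C; then 25, 80 °C
Reagents that add atoms: angelic acid (second equivalent) C/C=C(/C)C(=O)O
Why: Yamaguchi-type acylation through the mixed anhydride, run without DMAP and with the anhydride in excess, should transfer one angeloyl group to each of the two hindered hydroxyls (C1 and C11) while avoiding Z to E isomerisation to tiglates.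

Step 19
Reactants: 28 bis-angelate silyl ether
Product: 29 target
Conditions: HF·pyridine, THF, 0 to 23 °C
Reagents that add atoms: none
Why: Acidic fluoride desilylation frees the C2 hydroxyl without the acyl migration that basic fluoride could cause.

Compound list
1 | 5-hydroxy-4-methylfuran-2(5H)-one | O=C1C=C(C)C(O)O1 | starting material
2 | (+)-menthol, (1S,2R,5S)-2-isopropyl-5-methylcyclohexan-1-ol | O[C@H]1C[C@@H](C)CC[C@@H]1C(C)C | starting material
3 | (5S)-5-[(1S,2R,5S)-menthyloxy]-4-methylfuran-2(5H)-one | CC1=CC(=O)O[C@@H]1O[C@H]2C[C@@H](C)CC[C@@H]2C(C)C | intermediate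
4 | (E)-4-methoxybut-3-en-2-one | CC(=O)/C=C/OC | starting material
5 | (E)-1-methoxy-3-(tert-butyldimethylsilyloxy)buta-1,3-diene | C=C(O[Si](C)(C)C(C)(C)C)/C=C/OC | intermediate
6 | cis-fused cycloadduct: 3-menthyloxy lactone fused to a 4-methoxy-6-silyloxycyclohexene, angular methyl on C10 | COC1C=C(O[Si](C)(C)C(C)(C)C)C[C@@]2(C)[C@@H]1C(=O)O[C@@H]2O[C@H]3C[C@@H](C)CC[C@@H]3C(C)C | intermediate
7 | diol: cis C5-CH2OH and C10-CH2OH on the methoxy silyl enol ether ring | COC1C=C(O[Si](C)(C)C(C)(C)C)C[C@](C)(CO)[C@@H]1CO | intermediate
8 | C4 mono-tosylate of 7 | COC1C=C(O[Si](C)(C)C(C)(C)C)C[C@](C)(CO)[C@@H]1COS(=O)(=O)c2ccc(C)cc2 | intermediate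
9 | C11 triethylsilyl ether of 8 | COC1C=C(O[Si](C)(C)C(C)(C)C)C[C@](C)(CO[Si](CC)(CC)CC)[C@@H]1COS(=O)(=O)c2ccc(C)cc2 | intermediate
10 | 3-methylbutan-2-one | CC(C)C(C)=O | starting material
11 | 3-methyl-2-(trimethylsilyloxy)but-2-ene | CC(C)=C(C)O[Si](C)(C)C | intermediate
12 | lithium 3-methylbut-2-en-2-olate | [Li+].CC(C)=C(C)[O-] | intermediate
13 | methyl ketone: C5-CH2-CMe2-C(O)CH3 arm, C11 OSiEt3, masked enone | COC1C=C(O[Si](C)(C)C(C)(C)C)C[C@](C)(CO[Si](CC)(CC)CC)[C@@H]1CC(C)(C)C(C)=O | intermediate
14 | carbinol from 13 (C2 epimers) | COC1C=C(O[Si](C)(C)C(C)(C)C)C[C@](C)(CO[Si](CC)(CC)CC)[C@@H]1CC(C)(C)C(C)O | intermediate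
15 | enone diol: 5-(hydroxymethyl)-5-methyl-4-(3-hydroxy-2,2-dimethylbutyl)cyclohex-2-enone, C4/C11 arms cis | O=C1C=C[C@@H](CC(C)(C)C(C)O)[C@@](C)(CO)C1 | intermediate
16 | C9-trifluoroacetyl derivative of 15 | O=C1C=C[C@@H](CC(C)(C)C(C)O)[C@@](C)(CO)C1C(=O)C(F)(F)F | intermediate
17 | α′-diazo enone diol (diazo on C9) | O=C1C=C[C@@H](CC(C)(C)C(C)O)[C@@](C)(CO)C1=[N+]=[N-] | intermediate
18 | α′-diazo enone keto aldehyde (C2 methyl ketone, C11 aldehyde) | O=C1C=C[C@@H](CC(C)(C)C(C)=O)[C@@](C)(C=O)C1=[N+]=[N-] | intermediate
19 | bicyclo[3.1.1]hept-3-en-2-one with formyl and methyl on C10 and the CMe2C(O)CH3 arm exo on C4 | CC(=O)C(C)(C)[C@H]1[C@@H]2C=CC(=O)[C@H]1[C@]2(C)C=O | intermediate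
20 | tricyclic bis-enone (C8 ketone with C6=C7; C2 ketone with C1=C11) | O=C1C=C[C@@]2(C)[C@@H]3C(=O)C=C[C@H]2[C@@H]3C1(C)C | intermediate
21 | C6-methyl adduct as C7=C8 trimethylsilyl enol ether, C6 methyl syn to the C4 bridge | O=C1C=C[C@@]2(C)[C@@H]3C(O[Si](C)(C)C)=C[C@@H](C)[C@H]2[C@@H]3C1(C)C | intermediate
22 | C2 carbinol of 21 (silyl enol ether intact) | O[C@@H]1C=C[C@@]2(C)[C@@H]3C(O[Si](C)(C)C)=C[C@@H](C)[C@H]2[C@@H]3C1(C)C | intermediate
23 | allylic alcohol ketone (C2–OH, C1=C11, C8 ketone) | O[C@@H]1C=C[C@@]2(C)[C@@H]3C(=O)C[C@@H](C)[C@H]2[C@@H]3C1(C)C | intermediate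
24 | C2 tert-butyldimethylsilyl ether of 23 | CC(C)(C)[Si](C)(C)O[C@@H]1C=C[C@@]2(C)[C@@H]3C(=O)C[C@@H](C)[C@H]2[C@@H]3C1(C)C | intermediate
25 | C1,C11 cis-diol, trans to the C2 silyloxy group | CC(C)(C)[Si](C)(C)O[C@@H]1[C@@H](O)[C@@H](O)[C@@]2(C)[C@@H]3C(=O)C[C@@H](C)[C@H]2[C@@H]3C1(C)C | intermediate
26 | angelic acid, (Z)-2-methylbut-2-enoic acid | C/C=C(/C)C(=O)O | starting material
27 | angelic 2,4,6-trichlorobenzoic anhydride | C/C=C(/C)C(=O)OC(=O)c1c(Cl)cc(Cl)cc1Cl | intermediate
28 | C1,C11 bis-angelate, C2 silyl ether | CC(C)(C)[Si](C)(C)O[C@@H]1[C@@H](OC(=O)/C(C)=C\C)[C@@H](OC(=O)/C(C)=C\C)[C@@]2(C)[C@@H]3C(=O)C[C@@H](C)[C@H]2[C@@H]3C1(C)C | intermediate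
29 | target bis-angelate (CNP0344448.1) | C/C=C(/C)C(=O)O[C@@H]1[C@@H](O)C(C)(C)[C@H]2[C@@H]3[C@H](C)CC(=O)[C@H]2[C@]3(C)[C@@H]1OC(=O)/C(C)=C\C | target

Total steps: 19. Longest linear sequence: 17 steps (1, 3–6, 8–19).

Steps most likely to fail

Step 13. The carbenoid may lose site selectivity: insertion into a C3 methyl C–H bond, ylide formation at the C2 ketone oxygen, or 1,2-migration of the formyl group could outrun closure of the strained four-membered ring. The fallback closes the seven-membered ring first, so that the insertion runs on a locked substrate in which C4–H is the only C–H bond within reach. It sets out from 15. Dess–Martin oxidation gives the diazo-free keto aldehyde enone F1. Aldol cyclodehydration with pyrrolidinium acetate then gives the cis-fused bicyclic dienone F2, whose only kinetically acidic position is C9; the amine salt activates the non-enolisable aldehyde as its iminium ion, so that C1 closes on C11 in preference to conjugate addition at C6. LiN(SiMe3)2 and CF3CO2CH2CF3 give the C9-trifluoroacetyl bicyclic dienone F3, and MsN3/Et3N the C9-diazo bicyclic dienone F4. Rh2(esp)2 in CH2Cl2 then effects the C4–H insertion and the route is rejoined at 20.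

Step 8. C-alkylation of a tetrasubstituted ketone enolate by a β-branched tosylate may be slow, leaving O-alkylation and proton transfer to dominate. The fallback uses the more nucleophilic ester enolate and builds the carbinol in two further operations. It sets out from 9: the lithium enolate of methyl isobutyrate (LDA, THF, DMPU) gives the methyl ester analogue of 13 F5; i-Bu2AlH at −78 °C gives the aldehyde from F5 F6; MeMgBr then returns to the route at 14.

Step 3. The β,β-disubstituted butenolide may be too sluggish a dienophile, so that the diene decays thermally before cycloaddition. The fallback activates the dienophile with a removable bromine. It sets out from 3: Br2 gives 3,4-dibromo-5-menthyloxy-4-methyldihydrofuran-2-one F7 and Et3N gives (5S)-3-bromo-5-menthyloxy-4-methylfuran-2(5H)-one F8; cycloaddition with 5 at lower temperature gives the ring-fusion bromo analogue of 6 F9; Bu3SnH/AIBN removes the bromine with hydrogen delivery to the convex face and returns to the route at 6.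

Further compounds
F1 | step 13 | diazo-free keto aldehyde enone | O=C1C=C[C@@H](CC(C)(C)C(C)=O)[C@@](C)(C=O)C1
F2 | step 13 | cis-fused bicyclic dienone (seven-membered ring closed, no cyclobutane) | O=C1C=C[C@H]2CC(C)(C)C(=O)C=C[C@@]2(C)C1
F3 | step 13 | C9-trifluoroacetyl bicyclic dienone | O=C1C=C[C@H]2CC(C)(C)C(=O)C=C[C@@]2(C)C1C(=O)C(F)(F)F
F4 | step 13 | C9-diazo bicyclic dienone | O=C1C=C[C@H]2CC(C)(C)C(=O)C=C[C@@]2(C)C1=[N+]=[N-]
F5 | step 8 | methyl ester analogue of 13 | COC1C=C(O[Si](C)(C)C(C)(C)C)C[C@](C)(CO[Si](CC)(CC)CC)[C@@H]1CC(C)(C)C(=O)OC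
F6 | step 8 | aldehyde from F5 | COC1C=C(O[Si](C)(C)C(C)(C)C)C[C@](C)(CO[Si](CC)(CC)CC)[C@@H]1CC(C)(C)C=O
F7 | step 3 | 3,4-dibromo-5-menthyloxy-4-methyldihydrofuran-2-one | CC1(Br)C(Br)C(=O)O[C@@H]1O[C@H]2C[C@@H](C)CC[C@@H]2C(C)C
F8 | step 3 | (5S)-3-bromo-5-menthyloxy-4-methylfuran-2(5H)-one | CC1=C(Br)C(=O)O[C@@H]1O[C@H]2C[C@@H](C)CC[C@@H]2C(C)C
F9 | step 3 | ring-fusion bromo analogue of 6 | COC1C=C(O[Si](C)(C)C(C)(C)C)C[C@@]2(C)[C@]1(Br)C(=O)O[C@@H]2O[C@H]3C[C@@H](C)CC[C@@H]3C(C)C
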